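A small charge of free base, 0.0600 M in blue and 0.100 M in grey, stands against 0.20 M of electrophile, less of it than of electrophile, and I ask what it does to the end of the reaction.

    free base ⇌ dormant form (K1 = 6.5, k1 = 0.0847 h⁻¹)
    electrophile + nucleophile → acid set free + target (k2 = 0.143 M⁻¹ h⁻¹)
    nucleophile + acid set free ⇌ protonated nucleophile, settled at all times (K3 = 7300 M⁻¹)
    acid set free + free base ⇌ salt of the base, settled at all times (K4 = 22.3 M⁻¹)
    crystals ⇌ acid set free, rate k5*(cs5 - [acid set free]) while solid is left; crystals form when [acid set free] > cs5 (cs5 = 7.6 mM, k5 = 0.107 h⁻¹)

| flask | electrophile | nucleophile | free base | time |
|---|---|---|---|---|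
| blue | 0.20 M | 0.500 M | 0.0600 M | 10 d |
| ochre | 0.20 M | 0.500 M | 0.0780 M | 10 d |
| grey | 0.20 M | 0.500 M | 0.100 M | 10 d |

- part of the electrophile that has reacted at the end, blue
- part of the electrophile that has reacted at the end, ochre
- part of the electrophile that has reacted at the end, grey
- what raising the concentration of free base from its lowest to its highest value here does to the part of the electrophile that has reacted (changes below 5 percentage points count as none) (no change / it falls / it rises)

- for acid set free the crystals are counted in
- as a solid, counted per litre of solution: crystals
- run time (blue): 10 d

I look for two ways in which the free base might change the outcome. The first is to win acid set free from the nucleophile. But at the start of grey, equilibrium constant times concentration is 3.21 powers of ten higher for the nucleophile, so I let each electrophile that reacts cost two nucleophiles, one to form target and one to hold the acid. The second is a shortage of nucleophile, which I read from the reserve ρ = 1.25, the nucleophile charged over two per electrophile charged: a shortage means ρ under one. These flasks stand 0.0969 powers of ten above one.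

The excess e = 0.100 M stays free, so I reckon acid set free at completion near 0.274 mM, less than the solubility 7.6 mM, and I expect no crystals. Free nucleophile is e plus two per electrophile left, so integrating the rate law gives, with D the powers of ten of the exponent:

D = 0.143 M⁻¹ h⁻¹ × e × 10 d in powers of ten = 1.49

part left = (ρ − 1) / (ρ × 10^D − 1) = 0.664%

Free base stands in neither line, so I commit to 99.3% in blue, 99.3% in ochre and 99.3% in grey, which means no change.

The forecast gives 99.3%, 99.3% and 99.3%, with no change, and says of the free base: “It is therefore irrelevant”.

The simulation gives 99.3% in blue, 99.3% in ochre and 99.3% in grey; raising the free base from blue to grey brings no change, a difference of 0 percentage points. At completion the reserve leaves 20.0% of the nucleophile unbound; blue holds 20.6% after 10.0 d and 20.1% after 100 d, with crystals at 0 M after 10.0 d. Grey with 0.30 M of nucleophile has a reserve of 0.750, under one, and there 75.2% of the electrophile reacts. The nucleophile, now the limiting reagent, is down to 1.6% of its charge, with 25% of the electrophile still there.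

The numbers of this flask are assumed; the flask was simulated.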